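## Retrosynthetic overview

1. Target 22 ⇐ bis-TBS ether 21; the last step is an acidic fluoride desilylation, so no base touches the labile C3–H.
2. 21 ⇐ silyloxydiene 7 + aryl dienynone 18 in one flask: Diels–Alder/aromatisation builds ring A, then a catalytic enantioselective oxa-Michael/protonation closes ring C and sets C3.
3. 7 ⇐ methyl acetoacetate + prenyl bromide; the prenyl group is fixed at the future C6 before the arene exists.
4. 18 ⇐ aryl Grignard (from 2,5-dimethoxyphenol) + penta-1,4-diyn-3-ol by carbomagnesiation, then oxidation.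
5. Ring order: B is bought; A and then C form in the same operation.

Assumption: the SMILES descriptor is read as (3S); 2,5-dimethoxyphenol and 0.5 M ethynylmagnesium bromide in THF are bought; which pseudo-enantiomeric cinchona catalyst gives (3S) must be fixed in a first screening run.

## Route

Step 1
Reactants: 1 methyl acetoacetate; 2 prenyl bromide (1-bromo-3-methylbut-2-ene)
Product: 5 methyl (2Z)-3-[(tert-butyldimethylsilyl)oxy]-7-methylocta-2,6-dienoate, via acetoacetate dianion 3 (not isolated), via ketoester sodium enolate 4 (not isolated)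
Conditions: NaH (1.05 equiv), THF, 0 °C; n-BuLi (1.05 equiv), 0 °C; 2 (1.0 equiv), 0 °C → rt; TBSCl (1.1 equiv), rt; non-aqueous work-up, distil
Reagents that add atoms: tert-butyldimethylsilyl chloride, CC(C)(C)[Si](C)(C)Cl
Why: Weiler dianion alkylation puts the prenyl group on the more nucleophilic γ-carbon, and the chelated Z-enolate that remains is O-silylated in the same pot (enolate O-silylation); no stereocentre is formed.

Step 2
Reactants: 5 methyl (2Z)-3-[(tert-butyldimethylsilyl)oxy]-7-methylocta-2,6-dienoate
Product: 7 (1Z,3Z)-3-[(tert-butyldimethylsilyl)oxy]-1-methoxy-7-methyl-1-[(trimethylsilyl)oxy]octa-1,3,6-triene (major isomer drawn; used as obtained), via lithium dienolate 6 (not isolated)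
Conditions: LDA (1.1 equiv), THF, −78 °C; TMSCl (1.2 equiv), −78 → 0 °C; pentane, filter, concentrate
Reagents that add atoms: chlorotrimethylsilane, C[Si](C)(C)Cl
Why: Chan-type diene synthesis, in which LDA removes a γ-proton of the vinylogous ester and the extended dienolate is silylated on the ester oxygen to give the 1-methoxy-1,3-bis(silyloxy)diene.

Step 3
Reactants: 8 2,5-dimethoxyphenol
Product: 9 4-bromo-2,5-dimethoxyphenol
Conditions: NBS (1.0 equiv), MeCN, −20 → 0 °C
Reagents that add atoms: N-bromosuccinimide, O=C1CCC(=O)N1Br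
Why: Electrophilic aromatic bromination goes to the position para to the free OH, which is the most activated and least hindered site.

Step 4
Reactants: 9 4-bromo-2,5-dimethoxyphenol
Product: 10 (4-bromo-2,5-dimethoxyphenoxy)(tert-butyl)dimethylsilane
Conditions: TBSCl, imidazole, DMF, rt
Reagents that add atoms: tert-butyldimethylsilyl chloride, CC(C)(C)[Si](C)(C)Cl
Why: Silyl ether formation masks the phenol for the organomagnesium chemistry and survives every step up to the final fluoride treatment.

Step 5
Reactants: 11 ethyl formate; 12 ethynylmagnesium bromide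
Product: 14 penta-1,4-diyn-3-ol, via propynal 13 (not isolated)
Conditions: 12 (2.1 equiv, 0.5 M in THF), 0 °C → rt; aqueous quench; used as a dried ether solution
Reagents that add atoms: none
Why: Double Grignard addition to a formate ester, in which the propynal formed after the first addition is more electrophilic than the ester and takes up the second acetylide.

Step 6
Reactants: 10 (4-bromo-2,5-dimethoxyphenoxy)(tert-butyl)dimethylsilane; 14 penta-1,4-diyn-3-ol
Product: 17 (±)-2-{4-[(tert-butyldimethylsilyl)oxy]-2,5-dimethoxyphenyl}pent-1-en-4-yn-3-ol, via arylmagnesium bromide 15 (not isolated), via chloromagnesium diynolate 16 (not isolated)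
Conditions: 10, Mg, LiCl, THF, rt; separately 14 (2.0 equiv), i-PrMgCl (2.0 equiv), Et2O, −30 °C; combine, CuI (15 mol %), −10 °C → rt; aqueous quench
Reagents that add atoms: none
Why: Duboudin-type copper-catalysed anti-carbomagnesiation of a propargylic magnesium alkoxide delivers the aryl group to the alkyne carbon next to the carbinol, giving the 1,1-disubstituted alkene; excess of the symmetric diynol limits reaction to one alkyne, and the racemic carbinol centre is removed in step 7.

Step 7
Reactants: 17 (±)-2-{4-[(tert-butyldimethylsilyl)oxy]-2,5-dimethoxyphenyl}pent-1-en-4-yn-3-ol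
Product: 18 2-{4-[(tert-butyldimethylsilyl)oxy]-2,5-dimethoxyphenyl}pent-1-en-4-yn-3-one
Conditions: activated MnO2 (15 equiv), CH2Cl2, 0 °C → rt; filter through Celite; use at once
Reagents that add atoms: none
Why: MnO2 oxidation of a doubly activated (allylic and propargylic) secondary alcohol under neutral conditions that leave the aryl silyl ether and terminal alkyne untouched.

Step 8
Reactants: 7 (1Z,3Z)-3-[(tert-butyldimethylsilyl)oxy]-1-methoxy-7-methyl-1-[(trimethylsilyl)oxy]octa-1,3,6-triene; 18 2-{4-[(tert-butyldimethylsilyl)oxy]-2,5-dimethoxyphenyl}pent-1-en-4-yn-3-one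
Product: 21 (3S)-7-[(tert-butyldimethylsilyl)oxy]-3-{4-[(tert-butyldimethylsilyl)oxy]-2,5-dimethoxyphenyl}-6-(3-methylbut-2-en-1-yl)-2,3-dihydro-4H-chromen-4-one, via Diels–Alder cycloadduct 19 (not isolated), via ortho-hydroxyaryl enone 20 (not isolated)
Conditions: 7 (1.5 equiv), PhMe, 0 → 40 °C; then MeOH (3 equiv), rt, 1 h; then the 3,5-bis(trifluoromethyl)phenyl squaramide of 9-amino-9-deoxy-epi-quinidine or of 9-amino-9-deoxy-epi-quinine (10 mol %, the pseudo-enantiomer that delivers (3S)-21), −30 °C; AcOH quench, cold silica filtration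
Reagents that add atoms: none
Why: Proposed new method: the nucleophilic C4 terminus of diene 7 bonds to the terminal carbon of the ynone in 18 (Diels–Alder benzannulation; closest known type is the regiospecific resorcinol synthesis from 1-alkoxy-1,3-bis(silyloxy)dienes and alkynyl ketones), loss of MeOSiMe3 aromatises ring A and frees the ortho-phenol of 20, and the bifunctional squaramide then deprotonates that phenol for a 6-endo-trig oxa-Michael addition onto the α-aryl enone (the ring closure known from base-mediated isoflavanone syntheses via 2'-hydroxy-α-methylenedeoxybenzoins) while its ammonium protonates one face of the resulting C3=C4 enolate, so ring C closes and C3 is set as (S) by catalyst-controlled enantioselective protonation (closest known type: cinchona-catalysed tandem conjugate addition–enantioselective protonation of α-substituted acceptors).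

Step 9
Reactants: 21 (3S)-7-[(tert-butyldimethylsilyl)oxy]-3-{4-[(tert-butyldimethylsilyl)oxy]-2,5-dimethoxyphenyl}-6-(3-methylbut-2-en-1-yl)-2,3-dihydro-4H-chromen-4-one
Product: 22 (3S)-7-hydroxy-3-(4-hydroxy-2,5-dimethoxyphenyl)-6-(3-methylbut-2-en-1-yl)-2,3-dihydro-4H-chromen-4-one
Conditions: HF·pyridine, THF, 0 °C → rt
Reagents that add atoms: none
Why: Fluoride-driven cleavage of both aryl silyl ethers (Si–F bond formation) in an acidic medium with no base strong enough to enolise C3–H and no strong acid that would cyclise the ortho-prenylphenol, so the (3S) centre is carried through unchanged.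

## Compound list

1 | methyl acetoacetate | COC(=O)CC(C)=O | starting material
2 | prenyl bromide (1-bromo-3-methylbut-2-ene) | CC(C)=CCBr | starting material
3 | sodium lithium dianion of methyl acetoacetate | [Na+].[Li+].COC(=O)[CH-]C(=O)[CH2-] | intermediate (not isolated)
4 | sodium enolate of methyl 7-methyl-3-oxooct-6-enoate | [Na+].COC(=O)[CH-]C(=O)CCC=C(C)C | intermediate (not isolated)
5 | methyl (2Z)-3-[(tert-butyldimethylsilyl)oxy]-7-methylocta-2,6-dienoate | COC(=O)/C=C(/CCC=C(C)C)O[Si](C)(C)C(C)(C)C | intermediate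
6 | lithium dienolate of 5 | [Li+].CO/C([O-])=C/C(O[Si](C)(C)C(C)(C)C)=C/CC=C(C)C | intermediate (not isolated)
7 | (1Z,3Z)-3-[(tert-butyldimethylsilyl)oxy]-1-methoxy-7-methyl-1-[(trimethylsilyl)oxy]octa-1,3,6-triene | CO/C(O[Si](C)(C)C)=C/C(O[Si](C)(C)C(C)(C)C)=C/CC=C(C)C | intermediate
8 | 2,5-dimethoxyphenol | COc1ccc(OC)c(O)c1 | starting material
9 | 4-bromo-2,5-dimethoxyphenol | COc1cc(O)c(OC)cc1Br | intermediate
10 | (4-bromo-2,5-dimethoxyphenoxy)(tert-butyl)dimethylsilane | COc1cc(O[Si](C)(C)C(C)(C)C)c(OC)cc1Br | intermediate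
11 | ethyl formate | CCOC=O | starting material
12 | ethynylmagnesium bromide | C#C[Mg]Br | starting material
13 | propynal | C#CC=O | intermediate (not isolated)
14 | penta-1,4-diyn-3-ol | C#CC(O)C#C | intermediate
15 | {4-[(tert-butyldimethylsilyl)oxy]-2,5-dimethoxyphenyl}magnesium bromide | COc1cc(O[Si](C)(C)C(C)(C)C)c(OC)cc1[Mg]Br | intermediate (not isolated)
16 | chloromagnesium penta-1,4-diyn-3-olate | C#CC(O[Mg]Cl)C#C | intermediate (not isolated)
17 | (±)-2-{4-[(tert-butyldimethylsilyl)oxy]-2,5-dimethoxyphenyl}pent-1-en-4-yn-3-ol | C=C(c1cc(OC)c(O[Si](C)(C)C(C)(C)C)cc1OC)C(O)C#C | intermediate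
18 | 2-{4-[(tert-butyldimethylsilyl)oxy]-2,5-dimethoxyphenyl}pent-1-en-4-yn-3-one | C=C(c1cc(OC)c(O[Si](C)(C)C(C)(C)C)cc1OC)C(=O)C#C | intermediate
19 | 1-{4-[(tert-butyldimethylsilyl)oxy]-6-methoxy-3-(3-methylbut-2-en-1-yl)-6-[(trimethylsilyl)oxy]cyclohexa-1,4-dien-1-yl}-2-{4-[(tert-butyldimethylsilyl)oxy]-2,5-dimethoxyphenyl}prop-2-en-1-one (racemic diastereomer mixture) | COC1(O[Si](C)(C)C)C=C(O[Si](C)(C)C(C)(C)C)C(CC=C(C)C)C=C1C(=O)C(=C)c1cc(OC)c(O[Si](C)(C)C(C)(C)C)cc1OC | intermediate (not isolated)
20 | 1-{4-[(tert-butyldimethylsilyl)oxy]-2-hydroxy-5-(3-methylbut-2-en-1-yl)phenyl}-2-{4-[(tert-butyldimethylsilyl)oxy]-2,5-dimethoxyphenyl}prop-2-en-1-one | C=C(C(=O)c1cc(CC=C(C)C)c(O[Si](C)(C)C(C)(C)C)cc1O)c1cc(OC)c(O[Si](C)(C)C(C)(C)C)cc1OC | intermediate (not isolated)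
21 | (3S)-7-[(tert-butyldimethylsilyl)oxy]-3-{4-[(tert-butyldimethylsilyl)oxy]-2,5-dimethoxyphenyl}-6-(3-methylbut-2-en-1-yl)-2,3-dihydro-4H-chromen-4-one | COc1cc([C@H]2COc3cc(O[Si](C)(C)C(C)(C)C)c(CC=C(C)C)cc3C2=O)c(OC)cc1O[Si](C)(C)C(C)(C)C | intermediate
22 | (3S)-7-hydroxy-3-(4-hydroxy-2,5-dimethoxyphenyl)-6-(3-methylbut-2-en-1-yl)-2,3-dihydro-4H-chromen-4-one | COc1cc([C@H]2COc3cc(O)c(CC=C(C)C)cc3C2=O)c(OC)cc1O | target

## Step count

Total steps: 9. Longest linear sequence: 6 (steps 3, 4, 6, 7, 8, 9).

## Three steps most likely to fail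

**Step 8 (annulation and enantioselective protonation).** Three things can go wrong: the diene may attack the enone CH2 of 18 instead of the ynone; 20 may close without the catalyst and give racemic material; and the level and sense of induction are untested. The fallback sets the stereocentre after ring closure instead of during it. It sets out from 20, formed in the same flask after the MeOH stage. Et3N at rt cyclises it to the racemic bis-TBS isoflavanone F1. LiHMDS and TMSCl in THF at −78 °C convert this into the 3-aryl-4-(trimethylsilyloxy)-2H-chromene F2. F2 is then protonated with a BINOL-derived N-triflyl thiophosphoramide (5 mol %) and phenol as the stoichiometric proton source in toluene, a known catalytic enantioselective protonation of silyl enol ethers of 2-aryl cyclic ketones. This comes back to the route at 21.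

**Step 6 (carbomagnesiation of the diynol).** The acetylenic C–H bonds of 14 can quench the aryl Grignard, and both alkynes can react. The fallback uses the well-precedented mono-alkyne version and adds the second alkyne later. It sets out from 10 through its Grignard 15. With propargyl alcohol (bought) and catalytic CuI in Et2O, 15 gives 2-{4-[(tert-butyldimethylsilyl)oxy]-2,5-dimethoxyphenyl}prop-2-en-1-ol F3. MnO2 oxidises this to the 2-arylprop-2-enal F4. 1,2-Addition of ethynylmagnesium bromide 12 in THF at −78 °C then comes back to the route at 17. Step 5 is no longer needed, and the net cost is one extra step.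

**Step 9 (final desilylation).** The C3–H is benzylic and α to the ketone, so ee can erode, and acid can cyclise the ortho-prenylphenol onto the alkene. The fallback reverses the order so that nothing follows creation of C3. It sets out from 20, isolated after the MeOH stage of step 8 (no base, so no ring closure). Aqueous HF in MeCN at 0 °C removes both silyl groups while no stereocentre exists yet, giving the triphenol enone 1-[2,4-dihydroxy-5-(3-methylbut-2-en-1-yl)phenyl]-2-(4-hydroxy-2,5-dimethoxyphenyl)prop-2-en-1-one F5. The enantioselective oxa-Michael/protonation is then run on F5 as the last operation, with the same type of squaramide (pseudo-enantiomer chosen for (3S)-22) or a chiral phosphoric acid if the acidic 7-OH ties up the amine. This comes back to the route at 22.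

## Further compounds

F1 | step 8 | racemic 7-[(tert-butyldimethylsilyl)oxy]-3-{4-[(tert-butyldimethylsilyl)oxy]-2,5-dimethoxyphenyl}-6-(3-methylbut-2-en-1-yl)-2,3-dihydro-4H-chromen-4-one | COc1cc(C2COc3cc(O[Si](C)(C)C(C)(C)C)c(CC=C(C)C)cc3C2=O)c(OC)cc1O[Si](C)(C)C(C)(C)C
F2 | step 8 | 7-[(tert-butyldimethylsilyl)oxy]-3-{4-[(tert-butyldimethylsilyl)oxy]-2,5-dimethoxyphenyl}-6-(3-methylbut-2-en-1-yl)-4-[(trimethylsilyl)oxy]-2H-chromene | COc1cc(C2=C(O[Si](C)(C)C)c3cc(CC=C(C)C)c(O[Si](C)(C)C(C)(C)C)cc3OC2)c(OC)cc1O[Si](C)(C)C(C)(C)C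
F3 | step 6 | 2-{4-[(tert-butyldimethylsilyl)oxy]-2,5-dimethoxyphenyl}prop-2-en-1-ol | C=C(CO)c1cc(OC)c(O[Si](C)(C)C(C)(C)C)cc1OC
F4 | step 6 | 2-{4-[(tert-butyldimethylsilyl)oxy]-2,5-dimethoxyphenyl}prop-2-enal | C=C(C=O)c1cc(OC)c(O[Si](C)(C)C(C)(C)C)cc1OC
F5 | step 9 | 1-[2,4-dihydroxy-5-(3-methylbut-2-en-1-yl)phenyl]-2-(4-hydroxy-2,5-dimethoxyphenyl)prop-2-en-1-one | C=C(C(=O)c1cc(CC=C(C)C)c(O)cc1O)c1cc(OC)c(O)cc1OC
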